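**Plan** (benzodioxine numbering: O1, C2 aryl, C3 methyl, O4, C4a, C5 OMe, C6, C7 propenyl, C8, C8a)
1. Cuts: first C7–propenyl (Suzuki–Miyaura on a C7 triflate). Then C2–aryl (Friedel–Crafts attack of syringol on the O1=C2 oxocarbenium ion, with C2 taken back to a lactone C=O). Last the O1–C8a bond, with O1 moved back onto C4a.
2. The last cut contracts the dioxane ring to a spiro-1,3-dioxolan-4-one on a cyclohexa-2,5-dienone. This comes from oxidative dearomatisation of a vanillin-derived 4-alkoxyphenol that carries a lactic acid unit on O4.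
3. Enabling feature: C4a (bearing O4) is para to C7 and lies between C5 (OMe, blocked) and C8a (H). With oxygen in place of propenyl at C7, ring A can exist as a p-quinone monoketal at C4a, and O1 at carboxylate level is a leaving group that can re-enter productively only at C8a.
4. Forward order: O4–C3 bond, C7 CHO to OH, five-membered spirolactone, enlargement to the six-membered lactone with rearomatisation, C7 triflate, C2 acetal, C2 aryl, C7 propenyl.
5. Stereochemistry: C3 (R) comes from ethyl (S)-lactate by Mitsunobu inversion and is not touched afterwards. C2 (R) follows from C3 by anti attack on the oxocarbenium ion and by equilibration of the p-hydroxybenzylic C2–O1 bond to the trans isomer. The E alkene comes from the E boronic acid.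

Key step: step 5

Remark: the descriptors read from the SMILES are (2R,3R), which is the trans-2-aryl-3-methyl arrangement. Compounds 1, 2, 11 and 13 are taken as commercial.

Step 1
Reactants: 1 vanillin (4-hydroxy-3-methoxybenzaldehyde); 2 ethyl (S)-lactate
Product: 3 ethyl (2R)-2-(4-formyl-2-methoxyphenoxy)propanoate
Conditions: PPh3, DIAD, THF, 0 °C → rt
Reagents that add atoms: none
Why: The Mitsunobu reaction of an acidic phenol with a lactate ester is a standard SN2 etherification that should invert the S carbinol centre cleanly and so set the future C3 as R.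

Step 2
Reactants: 3 ethyl (2R)-2-(4-formyl-2-methoxyphenoxy)propanoate
Product: 4 ethyl (2R)-2-[4-(formyloxy)-2-methoxyphenoxy]propanoate
Conditions: mCPBA, CH2Cl2, rt
Reagents that add atoms: mCPBA, O=C(OO)c1cccc(Cl)c1
Why: Baeyer–Villiger oxidation of a benzaldehyde with a para alkoxy group proceeds by aryl migration and should give the aryl formate, which replaces the formyl carbon at the future C7 by the oxygen needed for dearomatisation without touching the stereocentre.

Step 3
Reactants: 4 ethyl (2R)-2-[4-(formyloxy)-2-methoxyphenoxy]propanoate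
Product: 5 (2R)-2-(4-hydroxy-2-methoxyphenoxy)propanoic acid
Conditions: LiOH, THF/H2O, 0 °C, Ar; then 1 M HCl
Reagents that add atoms: lithium hydroxide, [Li+].[OH-]
Why: Cold saponification cleaves the labile formate and the ethyl ester in one operation, and 2-aryloxypropanoates are known to survive such conditions without loss of configuration.

Step 4
Reactants: 5 (2R)-2-(4-hydroxy-2-methoxyphenoxy)propanoic acid
Product: 6 (3R)-6-methoxy-3-methyl-1,4-dioxaspiro[4.5]deca-6,9-diene-2,8-dione (both epimers at spiro C5)
Conditions: PhI(OAc)2, MeCN, 4 Å MS, 0 °C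
Reagents that add atoms: none
Why: Hypervalent iodine oxidative dearomatisation of a 4-alkoxyphenol, with 5-exo capture of the phenoxenium-type intermediate at the alkoxy-bearing para carbon by the tethered carboxylic acid, is the established route to quinone monoketal spirolactones; the new spiro centre need not be controlled because step 5 erases it.

Step 5
Reactants: 6 (3R)-6-methoxy-3-methyl-1,4-dioxaspiro[4.5]deca-6,9-diene-2,8-dione
Product: 7 (3R)-7-hydroxy-5-methoxy-3-methyl-2,3-dihydro-1,4-benzodioxin-2-one
Conditions: TfOH (10 mol %), HFIP/CH2Cl2 1:4, 0.01 M, 4 Å MS, 0 °C → rt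
Reagents that add atoms: none
Why: Proposed new method: Brønsted acid in the ionising, non-nucleophilic medium protonates the C8 carbonyl of 6 and loosens the C5–O1 acylal bond, so that the carboxylate oxygen O1 slides suprafacially from the spiro carbon C5 to the neighbouring cationic carbon C10 while the ether oxygen O4 holds C5 as an oxocarbenium ion, and loss of H-10 then aromatises ring A to the phenol 7. The closest known reaction types are the dienone–phenol rearrangement of spiro[4.5]decadienones, which enlarges the five-membered spiro ring to a fused six-membered ring, and the acid-induced 1,2-acyloxy shift of p-quinol acetates; neither has been shown on a spiro-1,3-dioxolan-4-one quinone monoketal. The six-membered ring is closed not by a cyclisation but by this 1,2-shift (three-centre transition state, or a tight carboxylate/oxocarbenium ion pair that recloses at C10), which turns the five-membered O1–C2–C3–O4–C5 ring into the six-membered O1–C2–C3–O4–C4a–C8a ring. No new stereocentre is formed: no bond to C3 is broken, so the lactate-derived R configuration is carried through, and the uncontrolled spiro centre becomes planar, so both epimers of 6 converge on 7. Two selectivities are needed: O1 and not O4 must migrate, which is secured because only the carboxylate is a competent nucleofuge and only the alkoxy oxygen O4 stabilises the cation left at C5 well; and C10 and not C6 must be the terminus, which is secured because C6 carries OMe and no H, so that a shift to C6 cannot aromatise and stays reversible. Aromatisation makes the productive shift irreversible and supplies the driving force.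

Step 6
Reactants: 7 (3R)-7-hydroxy-5-methoxy-3-methyl-2,3-dihydro-1,4-benzodioxin-2-one
Product: 8 (3R)-5-methoxy-3-methyl-2-oxo-2,3-dihydro-1,4-benzodioxin-7-yl trifluoromethanesulfonate
Conditions: Tf2O, pyridine, CH2Cl2, −20 °C
Reagents that add atoms: triflic anhydride, O=S(=O)(OS(=O)(=O)C(F)(F)F)C(F)(F)F
Why: Standard O-triflation of a phenol under cold, weakly basic conditions, which the aryl lactone and its alpha stereocentre should tolerate, turns the helper oxygen at C7 into a cross-coupling handle and lowers the electron density of ring A for step 8.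

Step 7
Reactants: 8 (3R)-5-methoxy-3-methyl-2-oxo-2,3-dihydro-1,4-benzodioxin-7-yl trifluoromethanesulfonate
Product: 10 (3R)-5-methoxy-3-methyl-7-(trifluoromethylsulfonyloxy)-2,3-dihydro-1,4-benzodioxin-2-yl acetate (both epimers at C2), via diisobutylaluminium hemiacetal 9 (not isolated)
Conditions: DIBAL-H (1.1 equiv), CH2Cl2, −78 °C; then pyridine, DMAP, Ac2O, −78 → 0 °C
Reagents that add atoms: DIBAL-H, CC(C)C[AlH]CC(C)C (its aluminium unit stays only in 9); acetic anhydride, CC(=O)OC(C)=O
Why: Reductive acetylation of a lactone delivers one hydride at −78 °C and traps the tetrahedral aluminium hemiacetal in situ by acylation before it can collapse, which should give the cyclic alpha-acetoxy ether with the ring intact; the configuration at C2 is irrelevant because it is ionised in step 8.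

Step 8
Reactants: 10 (3R)-5-methoxy-3-methyl-7-(trifluoromethylsulfonyloxy)-2,3-dihydro-1,4-benzodioxin-2-yl acetate; 11 syringol (2,6-dimethoxyphenol)
Product: 12 (2R,3R)-2-(4-hydroxy-3,5-dimethoxyphenyl)-5-methoxy-3-methyl-2,3-dihydro-1,4-benzodioxin-7-yl trifluoromethanesulfonate
Conditions: 11 (1.2 equiv), BF3·OEt2 (0.3 equiv), CH2Cl2, −40 → −10 °C
Reagents that add atoms: none
Why: The Lewis acid ionises the acetate to the cyclic O1=C2 oxocarbenium ion, which is attacked by C4 of syringol (para to OH, the site also used in its Duff formylation) in a Friedel–Crafts arylation of the aryl C-glycosylation type; the aryl group enters anti to the C3 methyl group, and because the p-hydroxybenzylic C2–O1 bond of the product ionises reversibly under these conditions, any cis isomer should drain to the diequatorial trans (2R,3R) isomer.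

Step 9
Reactants: 12 (2R,3R)-2-(4-hydroxy-3,5-dimethoxyphenyl)-5-methoxy-3-methyl-2,3-dihydro-1,4-benzodioxin-7-yl trifluoromethanesulfonate; 13 (E)-prop-1-en-1-ylboronic acid
Product: 14 4-[(2R,3R)-5-methoxy-3-methyl-7-[(E)-prop-1-en-1-yl]-2,3-dihydro-1,4-benzodioxin-2-yl]-2,6-dimethoxyphenol (target)
Conditions: 13 (1.5 equiv), Pd(dppf)Cl2 (5 mol %), K3PO4, THF/H2O, 45 °C
Reagents that add atoms: none
Why: Suzuki–Miyaura coupling of an aryl triflate with an E-alkenylboronic acid proceeds with retention of alkene geometry and tolerates the free phenol, and the mild temperature should keep base-induced opening of the benzylic C2–O1 bond, which could in any case only return the more stable trans isomer, to a minimum.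

**Compound list**
1 | vanillin | COc1cc(C=O)ccc1O | starting material
2 | ethyl (S)-lactate | C[C@H](O)C(=O)OCC | starting material
3 | ethyl (2R)-2-(4-formyl-2-methoxyphenoxy)propanoate | C[C@@H](Oc1ccc(C=O)cc1OC)C(=O)OCC | intermediate
4 | ethyl (2R)-2-[4-(formyloxy)-2-methoxyphenoxy]propanoate | C[C@@H](Oc1ccc(OC=O)cc1OC)C(=O)OCC | intermediate
5 | (2R)-2-(4-hydroxy-2-methoxyphenoxy)propanoic acid | C[C@@H](Oc1ccc(O)cc1OC)C(=O)O | intermediate
6 | (3R)-6-methoxy-3-methyl-1,4-dioxaspiro[4.5]deca-6,9-diene-2,8-dione | C[C@H]1OC2(OC1=O)C=CC(=O)C=C2OC | intermediate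
7 | (3R)-7-hydroxy-5-methoxy-3-methyl-2,3-dihydro-1,4-benzodioxin-2-one | C[C@H]1Oc2c(OC)cc(O)cc2OC1=O | intermediate
8 | (3R)-5-methoxy-3-methyl-2-oxo-2,3-dihydro-1,4-benzodioxin-7-yl trifluoromethanesulfonate | C[C@H]1Oc2c(OC)cc(OS(=O)(=O)C(F)(F)F)cc2OC1=O | intermediate
9 | diisobutylaluminium hemiacetal of 8 | C[C@H]1Oc2c(OC)cc(OS(=O)(=O)C(F)(F)F)cc2OC1O[Al](CC(C)C)CC(C)C | intermediate
10 | (3R)-5-methoxy-3-methyl-7-(trifluoromethylsulfonyloxy)-2,3-dihydro-1,4-benzodioxin-2-yl acetate | C[C@H]1Oc2c(OC)cc(OS(=O)(=O)C(F)(F)F)cc2OC1OC(C)=O | intermediate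
11 | syringol (2,6-dimethoxyphenol) | COc1cccc(OC)c1O | starting material
12 | (2R,3R)-2-(4-hydroxy-3,5-dimethoxyphenyl)-5-methoxy-3-methyl-2,3-dihydro-1,4-benzodioxin-7-yl trifluoromethanesulfonate | O=S(=O)(Oc1cc(OC)c2c(c1)O[C@H](c1cc(OC)c(O)c(OC)c1)[C@@H](C)O2)C(F)(F)F | intermediate
13 | (E)-prop-1-en-1-ylboronic acid | C/C=C/B(O)O | starting material
14 | 4-[(2R,3R)-5-methoxy-3-methyl-7-[(E)-prop-1-en-1-yl]-2,3-dihydro-1,4-benzodioxin-2-yl]-2,6-dimethoxyphenol | C/C=C/c1cc(OC)c2c(c1)O[C@H](c1cc(OC)c(O)c(OC)c1)[C@@H](C)O2 | target

Total step count: 9. Longest linear sequence: 9 (steps 1–9).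

**Steps most likely to fail**

Step 5 (Proposed new method).
- What may go wrong: the ketal may ionise without migration, followed by hydrolytic loss of the lactate unit. The phenolic product may be arylated intermolecularly by the cation. The ether oxygen may migrate instead of the carboxylate oxygen.
- Fallback (known chemistry): it sets out from 2 and comes back at 7.
  - Mitsunobu coupling of 2 with commercial 3,4-dihydroxy-5-methoxybenzaldehyde takes place at the more acidic 4-OH (para to CHO). It gives ethyl (2R)-2-(4-formyl-2-hydroxy-6-methoxyphenoxy)propanoate F1.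
  - PPTS in hot toluene closes the lactone to (3R)-5-methoxy-3-methyl-2-oxo-2,3-dihydro-1,4-benzodioxine-7-carbaldehyde F2.
  - Baeyer–Villiger oxidation with mCPBA gives (3R)-5-methoxy-3-methyl-2-oxo-2,3-dihydro-1,4-benzodioxin-7-yl formate F3.
  - The formyl group of F3 is removed with aqueous NaHCO3 in THF to give 7.

Step 8.
- What may go wrong: syringol may attack through C3 or through oxygen instead of C4. The benzylic ether of the product may re-ionise and be captured by a second syringol. The oxocarbenium ion may lose a proton, which erodes the C3 configuration.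
- Fallback: it sets out from 10 and comes back at 12.
  - TMSBr (CH2Cl2, 0 °C) converts 10 into the alpha-bromo ether (3R)-2-bromo-5-methoxy-3-methyl-2,3-dihydro-1,4-benzodioxin-7-yl trifluoromethanesulfonate F4.
  - Commercial 4-bromo-2,6-dimethoxyphenol is silylated (TBSCl, imidazole) to (4-bromo-2,6-dimethoxyphenoxy)(tert-butyl)dimethylsilane F5.
  - F5 is converted (Mg, THF) into [4-(tert-butyldimethylsilyloxy)-3,5-dimethoxyphenyl]magnesium bromide F6.
  - The classical alpha-halo ether/Grignard coupling of F4 with F6 (−78 → 0 °C) fixes the aryl position through the C–Mg bond and runs without acid. It gives (2R,3R)-2-[4-(tert-butyldimethylsilyloxy)-3,5-dimethoxyphenyl]-5-methoxy-3-methyl-2,3-dihydro-1,4-benzodioxin-7-yl trifluoromethanesulfonate F7.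
  - KHF2 in MeOH frees the phenol and gives 12.

Step 7.
- What may go wrong: the tetrahedral aluminium hemiacetal may collapse with loss of the aryloxide. Over-reduction or acetylation of the ring-opened phenol would follow.
- Fallback: it sets out from 8 and comes back at 10.
  - LiBH4 (THF, 0 °C) reduces the lactone fully to 3-hydroxy-4-{[(2R)-1-hydroxypropan-2-yl]oxy}-5-methoxyphenyl trifluoromethanesulfonate F8.
  - Parikh–Doering oxidation of the primary alcohol gives the aldehyde, which closes spontaneously to the lactol (3R)-2-hydroxy-5-methoxy-3-methyl-2,3-dihydro-1,4-benzodioxin-7-yl trifluoromethanesulfonate F9.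
  - Ac2O/pyridine gives 10.

Further compounds
F1 | step 5 | ethyl (2R)-2-(4-formyl-2-hydroxy-6-methoxyphenoxy)propanoate | C[C@@H](Oc1c(O)cc(C=O)cc1OC)C(=O)OCC
F2 | step 5 | (3R)-5-methoxy-3-methyl-2-oxo-2,3-dihydro-1,4-benzodioxine-7-carbaldehyde | C[C@H]1Oc2c(OC)cc(C=O)cc2OC1=O
F3 | step 5 | (3R)-5-methoxy-3-methyl-2-oxo-2,3-dihydro-1,4-benzodioxin-7-yl formate | C[C@H]1Oc2c(OC)cc(OC=O)cc2OC1=O
F4 | step 8 | (3R)-2-bromo-5-methoxy-3-methyl-2,3-dihydro-1,4-benzodioxin-7-yl trifluoromethanesulfonate | C[C@H]1Oc2c(OC)cc(OS(=O)(=O)C(F)(F)F)cc2OC1Br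
F5 | step 8 | (4-bromo-2,6-dimethoxyphenoxy)(tert-butyl)dimethylsilane | COc1cc(Br)cc(OC)c1O[Si](C)(C)C(C)(C)C
F6 | step 8 | [4-(tert-butyldimethylsilyloxy)-3,5-dimethoxyphenyl]magnesium bromide | COc1cc([Mg]Br)cc(OC)c1O[Si](C)(C)C(C)(C)C
F7 | step 8 | (2R,3R)-2-[4-(tert-butyldimethylsilyloxy)-3,5-dimethoxyphenyl]-5-methoxy-3-methyl-2,3-dihydro-1,4-benzodioxin-7-yl trifluoromethanesulfonate | O=S(=O)(Oc1cc(OC)c2c(c1)O[C@H](c1cc(OC)c(O[Si](C)(C)C(C)(C)C)c(OC)c1)[C@@H](C)O2)C(F)(F)F
F8 | step 7 | 3-hydroxy-4-{[(2R)-1-hydroxypropan-2-yl]oxy}-5-methoxyphenyl trifluoromethanesulfonate | C[C@H](CO)Oc1c(O)cc(OS(=O)(=O)C(F)(F)F)cc1OC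
F9 | step 7 | (3R)-2-hydroxy-5-methoxy-3-methyl-2,3-dihydro-1,4-benzodioxin-7-yl trifluoromethanesulfonate | C[C@H]1Oc2c(OC)cc(OS(=O)(=O)C(F)(F)F)cc2OC1O
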